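**Plan**
- Retrosynthesis: target 13 is first re-protected (three O-benzyl groups, 5-O-methyl) to chromone 12. Ring C is then cut at O1–C8a to the open-chain diketone 11, the chain at C2–C3 to ketone 5 and aroyl chloride 9, and 5 at C4–C4a.
- Forward: C4–C4a (aryllithium plus Weinreb amide) and C2–C3 (enolate C-acylation) join the purchased rings A and B through a three-carbon chain. Ring C is the only ring made, closed by anodic O1–C8a bond formation, and a global deprotection ends the route.
- Enabling feature: O1 links C2 to ring A at C8a, the carbon ortho to the acyl-bearing C4a. In 11 this is the single free C–H ortho to the ketone of a 2,4,5-trimethoxyphenyl ring, so the ring oxygen can be introduced by dehydrogenation and no ortho hydroxyl or halogen is needed.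
- Stereochemistry: the target has no stereocentre; the one transient centre (C3 of 11, racemic) becomes sp2 on ring closure.

Key step: step 6

Remark: atoms carry flavone numbers throughout (O1, C2, C3, C4, C4a, C5–C8, C8a; ring B primed), also in open-chain compounds; 1, 2 and 6 are taken to be purchasable.

Step 1
Reactants: 1 1-bromo-2,4,5-trimethoxybenzene; 2 2-(benzyloxy)-N-methoxy-N-methylacetamide
Product: 5 2-(benzyloxy)-1-(2,4,5-trimethoxyphenyl)ethan-1-one, via (2,4,5-trimethoxyphenyl)lithium 3 (not isolated), via lithium hemiaminal alkoxide 4 (not isolated)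
Conditions: n-BuLi, THF, −78 °C; then 2, −78 → 0 °C; aq NH4Cl
Reagents that add atoms: none
Why: Bromine–lithium exchange followed by Weinreb ketone synthesis; the aryllithium adds only once because the five-membered lithium chelate 4 persists until the aqueous quench, so the ketone is released on work-up and the acid-sensitive benzyl ether never meets a Lewis acid.

Step 2
Reactants: 6 3,5-dihydroxy-4-methoxybenzoic acid
Product: 7 benzyl 3,5-bis(benzyloxy)-4-methoxybenzoate
Conditions: BnBr (3.5 equiv), K2CO3, DMF, 60 °C
Reagents that add atoms: benzyl bromide, BrCc1ccccc1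
Why: Williamson-type O-alkylation: K2CO3 deprotonates the carboxylic acid and both phenols and each anion displaces bromide from benzyl bromide (SN2), so ether and ester formation occur together and the 4-O-methyl group is untouched.

Step 3
Reactants: 7 benzyl 3,5-bis(benzyloxy)-4-methoxybenzoate
Product: 8 3,5-bis(benzyloxy)-4-methoxybenzoic acid
Conditions: KOH, THF/MeOH/H2O, 60 °C; then aq HCl
Reagents that add atoms: potassium hydroxide, [K+].[OH-]
Why: Ester saponification with hydroxide cleaves only the benzyl ester, since aryl benzyl ethers and the aryl methyl ether are inert to aqueous base.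

Step 4
Reactants: 8 3,5-bis(benzyloxy)-4-methoxybenzoic acid
Product: 9 3,5-bis(benzyloxy)-4-methoxybenzoyl chloride
Conditions: (COCl)2, DMF (cat.), CH2Cl2, 0 °C → rt; concentrate, use crude
Reagents that add atoms: oxalyl chloride, O=C(Cl)C(=O)Cl
Why: DMF-catalysed acid chloride formation through the Vilsmeier-type chloroiminium salt; only gases form beside the product and the benzyl ethers tolerate these Lewis-acid-free conditions.

Step 5
Reactants: 5 2-(benzyloxy)-1-(2,4,5-trimethoxyphenyl)ethan-1-one; 9 3,5-bis(benzyloxy)-4-methoxybenzoyl chloride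
Product: 11 2-(benzyloxy)-1-[3,5-bis(benzyloxy)-4-methoxyphenyl]-3-(2,4,5-trimethoxyphenyl)propane-1,3-dione (racemic), via lithium (Z)-enolate 10 (not isolated)
Conditions: LiN(SiMe3)2 (2.1 equiv), THF, −78 °C; then 9, −78 → 0 °C; aq NH4Cl
Reagents that add atoms: none
Why: Claisen-type C-acylation of a ketone enolate with an aroyl chloride: the chelated lithium enolate 10 attacks 9 at carbon to form C2–C3, and the second equivalent of base converts the more acidic 1,3-diketone into its enolate, which shields it from a second acylation until the quench.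

Step 6
Reactants: 11 2-(benzyloxy)-1-[3,5-bis(benzyloxy)-4-methoxyphenyl]-3-(2,4,5-trimethoxyphenyl)propane-1,3-dione
Product: 12 3-(benzyloxy)-2-[3,5-bis(benzyloxy)-4-methoxyphenyl]-5,7,8-trimethoxy-4H-chromen-4-one
Conditions: constant-current electrolysis (undivided cell, graphite anode, Pt cathode, 5 mA cm−2, 2.2 F mol−1), Bu4NBF4 (0.1 M), (CF3)2CHOH, rt
Reagents that add atoms: none
Why: Proposed new method: anodic removal of one electron from ring A of 11, whose para-dimethoxy pattern makes it the most easily oxidised π system, should give an arene radical cation that is trapped at C8a by the oxygen on C2 (the enol OH, or the ring-B-side carbonyl oxygen with later loss of the C3 proton), and loss of a second electron and a proton restores aromaticity while the cathode turns the two protons into H2. The closest known reaction type is anodic dehydrogenative aryl C–H/O–H cyclisation in (CF3)2CHOH, as in the lactonisation of biaryl-2-carboxylic acids to benzocoumarins, alongside oxidant-mediated closures of an enol oxygen onto electron-rich arenes in benzofuran syntheses. Ring C closes as a six-membered ring by O-attack on the trigonal carbon C8a (6-exo-trig with respect to the C8–C8a π bond), and no other ring size is within reach of this oxygen. No stereocentre is created, and the racemic C3 centre of 11 becomes sp2. The step needs (a) oxidation of ring A in preference to ring B, the enol and the benzyl ethers, which the lower potential of the 1,2,4-trioxygenated ring and the radical-cation-stabilising, weakly nucleophilic solvent should secure, and (b) closure at C8a–H and not at the methoxy-bearing C5, which should follow because only the C8a adduct can rearomatise by irreversible proton loss whereas ipso addition is reversible. The charge is held just above 2 F mol−1 so that the hydrogen-bonded γ-pyranone product is not oxidised further.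

Step 7
Reactants: 12 3-(benzyloxy)-2-[3,5-bis(benzyloxy)-4-methoxyphenyl]-5,7,8-trimethoxy-4H-chromen-4-one
Product: 13 3,5-dihydroxy-2-(3,5-dihydroxy-4-methoxyphenyl)-7,8-dimethoxy-4H-chromen-4-one
Conditions: BCl3 (8 equiv), C6HMe5 (6 equiv), CH2Cl2, −78 → 0 °C; then MeOH, H2O
Reagents that add atoms: none
Why: Lewis-acid ether cleavage with BCl3: the benzyl ethers ionise at −78 °C with pentamethylbenzene trapping the benzyl cations, and on warming the 5-O-methyl ether, held in a six-membered boron chelate with the C4 carbonyl, is demethylated by chloride, whereas the 7-, 8- and 4'-O-methyl groups lack such a chelate and should survive.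

**Compound list**
1 | 1-bromo-2,4,5-trimethoxybenzene | COc1cc(OC)c(Br)cc1OC | starting material
2 | 2-(benzyloxy)-N-methoxy-N-methylacetamide | CON(C)C(=O)COCc1ccccc1 | starting material
3 | (2,4,5-trimethoxyphenyl)lithium (formed in the flask in step 1) | [Li]c1cc(OC)c(OC)cc1OC | intermediate
4 | lithium 2-(benzyloxy)-1-[methoxy(methyl)amino]-1-(2,4,5-trimethoxyphenyl)ethan-1-olate (racemic chelate, formed in the flask in step 1) | COc1cc(OC)c(C(O[Li])(COCc2ccccc2)N(C)OC)cc1OC | intermediate
5 | 2-(benzyloxy)-1-(2,4,5-trimethoxyphenyl)ethan-1-one | COc1cc(OC)c(C(=O)COCc2ccccc2)cc1OC | intermediate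
6 | 3,5-dihydroxy-4-methoxybenzoic acid | COc1c(O)cc(C(=O)O)cc1O | starting material
7 | benzyl 3,5-bis(benzyloxy)-4-methoxybenzoate | COc1c(OCc2ccccc2)cc(C(=O)OCc2ccccc2)cc1OCc1ccccc1 | intermediate
8 | 3,5-bis(benzyloxy)-4-methoxybenzoic acid | COc1c(OCc2ccccc2)cc(C(=O)O)cc1OCc1ccccc1 | intermediate
9 | 3,5-bis(benzyloxy)-4-methoxybenzoyl chloride | COc1c(OCc2ccccc2)cc(C(=O)Cl)cc1OCc1ccccc1 | intermediate
10 | lithium (Z)-2-(benzyloxy)-1-(2,4,5-trimethoxyphenyl)ethen-1-olate (formed in the flask in step 5) | [Li]O/C(=C\OCc1ccccc1)c1cc(OC)c(OC)cc1OC | intermediate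
11 | 2-(benzyloxy)-1-[3,5-bis(benzyloxy)-4-methoxyphenyl]-3-(2,4,5-trimethoxyphenyl)propane-1,3-dione (racemic) | COc1cc(OC)c(C(=O)C(OCc2ccccc2)C(=O)c2cc(OCc3ccccc3)c(OC)c(OCc3ccccc3)c2)cc1OC | intermediate
12 | 3-(benzyloxy)-2-[3,5-bis(benzyloxy)-4-methoxyphenyl]-5,7,8-trimethoxy-4H-chromen-4-one | COc1cc(OC)c2c(=O)c(OCc3ccccc3)c(-c3cc(OCc4ccccc4)c(OC)c(OCc4ccccc4)c3)oc2c1OC | intermediate
13 | 3,5-dihydroxy-2-(3,5-dihydroxy-4-methoxyphenyl)-7,8-dimethoxy-4H-chromen-4-one | COc1cc(O)c2c(=O)c(O)c(-c3cc(O)c(OC)c(O)c3)oc2c1OC | target

**Step count**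
Total: 7 steps. Longest linear sequence: 6 steps (6 → 7 → 8 → 9 → 11 → 12 → 13, steps 2–7).

**Steps most likely to fail**

Step 6 (the unprecedented step). The electron may be taken from the enol or from ring B instead of ring A, the oxygen may add ipso at C5 with loss of the methyl group, or the chromone may be oxidised further on ring A. The fallback uses known chemistry, sets out from ketone 5 and comes back at chromone 12; it installs the C8a oxygen before the chain is completed. Ketone-directed ortho C–H hydroxylation of 5 [Pd(OCOCF3)2 (cat.), PhI(OCOCF3)2, 1,2-dichloroethane, 80 °C, aqueous work-up], for which C8a is the only free ortho position, should give 2-(benzyloxy)-1-(2-hydroxy-3,4,6-trimethoxyphenyl)ethan-1-one F1. O-Acylation of the phenol with acid chloride 9 (Et3N, DMAP, CH2Cl2) gives 2-[(benzyloxy)acetyl]-3,5,6-trimethoxyphenyl 3,5-bis(benzyloxy)-4-methoxybenzoate F2. Baker–Venkataraman rearrangement (LiN(SiMe3)2, THF, −20 °C) then gives 2-(benzyloxy)-1-[3,5-bis(benzyloxy)-4-methoxyphenyl]-3-(2-hydroxy-3,4,6-trimethoxyphenyl)propane-1,3-dione F3, and acid-catalysed cyclodehydration (TsOH cat., toluene, 80 °C) closes ring C to 12.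

Step 5. The enolate may be acylated on oxygen to an enol ester, the product may be acylated a second time, or the electron-rich aroyl chloride may react too slowly. The fallback sets out from benzyl ester 7 and ketone 5 and comes back at diketone 11; it replaces acylation by aldol addition and oxidation. LiAlH4 (THF, 0 °C) reduces 7 to [3,5-bis(benzyloxy)-4-methoxyphenyl]methanol F4, and MnO2 (CH2Cl2, rt) oxidises this to 3,5-bis(benzyloxy)-4-methoxybenzaldehyde F5. Aldol addition of enolate 10 (from 5, LiN(SiMe3)2, THF, −78 °C) to F5 gives 2-(benzyloxy)-3-[3,5-bis(benzyloxy)-4-methoxyphenyl]-3-hydroxy-1-(2,4,5-trimethoxyphenyl)propan-1-one F6 as a diastereomer mixture of no consequence, and Dess–Martin periodinane (CH2Cl2, rt) oxidises the carbinol to 11.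

Step 7. A non-chelated methyl ether may be lost (above all the 4'-O-methyl once the neighbouring oxygens carry boron), the 5-O-methyl ether may be cleaved incompletely, or released benzyl cations may alkylate the electron-rich rings. The fallback sets out from 12 and comes back at 13; it separates the two cleavages. Hydrogenolysis (H2, Pd/C, THF/MeOH, rt) removes the benzyl groups to give 2-(3,5-dihydroxy-4-methoxyphenyl)-3-hydroxy-5,7,8-trimethoxy-4H-chromen-4-one F7, and AlCl3 in MeCN (rt) then cleaves only the 5-O-methyl ether through the aluminium chelate with the C4 carbonyl, giving 13.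

Further compounds
F1 | step 6 | 2-(benzyloxy)-1-(2-hydroxy-3,4,6-trimethoxyphenyl)ethan-1-one | COc1cc(OC)c(C(=O)COCc2ccccc2)c(O)c1OC
F2 | step 6 | 2-[(benzyloxy)acetyl]-3,5,6-trimethoxyphenyl 3,5-bis(benzyloxy)-4-methoxybenzoate | COc1cc(OC)c(C(=O)COCc2ccccc2)c(OC(=O)c2cc(OCc3ccccc3)c(OC)c(OCc3ccccc3)c2)c1OC
F3 | step 6 | 2-(benzyloxy)-1-[3,5-bis(benzyloxy)-4-methoxyphenyl]-3-(2-hydroxy-3,4,6-trimethoxyphenyl)propane-1,3-dione (racemic) | COc1cc(OC)c(C(=O)C(OCc2ccccc2)C(=O)c2cc(OCc3ccccc3)c(OC)c(OCc3ccccc3)c2)c(O)c1OC
F4 | step 5 | [3,5-bis(benzyloxy)-4-methoxyphenyl]methanol | COc1c(OCc2ccccc2)cc(CO)cc1OCc1ccccc1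
F5 | step 5 | 3,5-bis(benzyloxy)-4-methoxybenzaldehyde | COc1c(OCc2ccccc2)cc(C=O)cc1OCc1ccccc1
F6 | step 5 | 2-(benzyloxy)-3-[3,5-bis(benzyloxy)-4-methoxyphenyl]-3-hydroxy-1-(2,4,5-trimethoxyphenyl)propan-1-one (racemic mixture of diastereomers) | COc1cc(OC)c(C(=O)C(OCc2ccccc2)C(O)c2cc(OCc3ccccc3)c(OC)c(OCc3ccccc3)c2)cc1OC
F7 | step 7 | 2-(3,5-dihydroxy-4-methoxyphenyl)-3-hydroxy-5,7,8-trimethoxy-4H-chromen-4-one | COc1cc(OC)c2c(=O)c(O)c(-c3cc(O)c(OC)c(O)c3)oc2c1OC
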